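**Retrosynthetic overview**

1. Target 25 is epigallocatechin 3-O-gallate joined 4β→8 to gallocatechin. The last moves are hydrogenolysis of fourteen benzyl ethers, galloylation of O3, and oxidation of a C3–B bond to C3–O with retention.
2. Feature: in the upper pyran ring C (O1, C2, C3, C4, C4a, C8a), ring B on C2 and the oxygen on C3 are cis, and both are trans to ring D (the benzo ring of the lower unit) on C4. A syn addition across a C2=C3 enol ether from the face away from ring D gives exactly this pattern.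
3. Key disconnection: the C2–C(ipso, ring B) and C3–B bonds, by three-component arylboration of (4R)-4-aryl-4H-chromene 16 with bromide 18 and diboron 19.
4. Chromene 16 comes from lactol 14, dihydrocoumarin 13 and 4-arylcoumarin 12 (copper hydride conjugate reduction sets C4), and 12 from Suzuki coupling of lower-unit 8-boronate 6 with coumarin triflate 11.
5. Ring order: rings D, F, E arrive intact in (+)-gallocatechin 1; ring A comes from acetophenone 7; ring C is closed as the coumarin lactone (step 6) and reshaped to the 4H-pyran (steps 9 to 11); ring B is attached in the key step; the galloyl ring comes last.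

Key step: step 13

Remark: 2',4',6'-trihydroxyacetophenone 7 and 3,4,5-tris(benzyloxy)benzoic acid 22 are taken as bought. Coumarin 12 is expected as slowly interconverting rotamers about the C4–C8 axis, and it is assumed that this axis leaves no stereochemical trace once C4 is sp3.

**Route**

Step 1
Reactants: 1 (+)-gallocatechin
Product: 2 5,7,3',4',5'-penta-O-benzyl-(+)-gallocatechin
Conditions: BnBr, K2CO3, DMF, rt, N2
Reagents that add atoms: benzyl bromide, BrCc1ccccc1
Why: Williamson etherification in which K2CO3 deprotonates only the five phenols, so the secondary 3-OH stays free and C2 and C3 are untouched.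

Step 2
Reactants: 2 5,7,3',4',5'-penta-O-benzyl-(+)-gallocatechin
Product: 3 hexa-O-benzyl-(+)-gallocatechin
Conditions: NaH, BnBr, DMF, 0 °C → rt
Reagents that add atoms: benzyl bromide, BrCc1ccccc1
Why: Williamson etherification of the secondary alkoxide, which masks the lower 3-OH so that only the upper O3 is free for galloylation later.

Step 3
Reactants: 3 hexa-O-benzyl-(+)-gallocatechin
Product: 4 8-bromo-hexa-O-benzyl-(+)-gallocatechin
Conditions: NBS (1.0 equiv), CH2Cl2, −78 °C → 0 °C
Reagents that add atoms: N-bromosuccinimide, O=C1CCC(=O)N1Br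
Why: Electrophilic aromatic bromination of the phloroglucinol-type ring D, which for 5,7-di-O-benzyl flavan-3-ol derivatives is known to go to C8 with one equivalent of NBS at low temperature.

Step 4
Reactants: 4 8-bromo-hexa-O-benzyl-(+)-gallocatechin
Product: 6 hexa-O-benzyl-(+)-gallocatechin 8-(pinacol boronate), via 8-lithio arene 5 (not isolated)
Conditions: n-BuLi, THF, −78 °C; then i-PrOBpin, −78 °C → rt
Reagents that add atoms: n-butyllithium, [Li]CCCC (lithium stays in intermediate 5 only); 2-isopropoxy-4,4,5,5-tetramethyl-1,3,2-dioxaborolane, CC(C)OB1OC(C)(C)C(C)(C)O1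
Why: Bromine–lithium exchange at C8 is faster than benzylic deprotonation at −78 °C, and the aryllithium is trapped by the borate ester (borylation of an aryllithium).

Step 5
Reactants: 7 2',4',6'-trihydroxyacetophenone
Product: 8 1-[2,4-bis(benzyloxy)-6-hydroxyphenyl]ethanone
Conditions: BnBr (2.1 equiv), K2CO3, DMF, rt → 60 °C
Reagents that add atoms: benzyl bromide, BrCc1ccccc1
Why: Williamson etherification that stops at the dibenzyl ether because the remaining ortho hydroxyl is hydrogen-bonded to the ketone and is the least nucleophilic.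

Step 6
Reactants: 8 1-[2,4-bis(benzyloxy)-6-hydroxyphenyl]ethanone
Product: 10 5,7-bis(benzyloxy)-4-hydroxycoumarin, via keto ester 9 (not isolated)
Conditions: NaH, (EtO)2CO, toluene, reflux; then aq. HCl
Reagents that add atoms: diethyl carbonate, CCOC(=O)OCC
Why: Claisen condensation of the ketone enolate with diethyl carbonate followed by lactonisation onto the phenoxide closes ring C (O1–C2 bond) as a 4-hydroxycoumarin, a standard route to this ring.

Step 7
Reactants: 10 5,7-bis(benzyloxy)-4-hydroxycoumarin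
Product: 11 5,7-bis(benzyloxy)-2-oxo-2H-chromen-4-yl trifluoromethanesulfonate
Conditions: Tf2O, Et3N, CH2Cl2, −10 °C
Reagents that add atoms: trifluoromethanesulfonic anhydride, O=S(=O)(OS(=O)(=O)C(F)(F)F)C(F)(F)F
Why: O-sulfonylation of the vinylogous acid gives a vinyl triflate that is activated for oxidative addition by the lactone carbonyl.

Step 8
Reactants: 6 hexa-O-benzyl-(+)-gallocatechin 8-(pinacol boronate); 11 5,7-bis(benzyloxy)-2-oxo-2H-chromen-4-yl trifluoromethanesulfonate
Product: 12 5,7-bis(benzyloxy)-4-(hexa-O-benzyl-(+)-gallocatechin-8-yl)coumarin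
Conditions: Pd(OAc)2 (5 mol%), SPhos (10 mol%), K3PO4, toluene/H2O (10:1), 80 °C
Reagents that add atoms: none
Why: Suzuki–Miyaura coupling of a 4-triflyloxycoumarin, with a dialkylbiarylphosphine chosen because it is known to couple 2,6-dialkoxyaryl boron reagents with hindered partners, forms the C4–C8 bond.

Step 9
Reactants: 12 5,7-bis(benzyloxy)-4-(hexa-O-benzyl-(+)-gallocatechin-8-yl)coumarin
Product: 13 (4R)-5,7-bis(benzyloxy)-4-(hexa-O-benzyl-(+)-gallocatechin-8-yl)chroman-2-one
Conditions: Cu(OAc)2·H2O (5 mol%), (S)-DTBM-SEGPHOS (5 mol%), (EtO)2MeSiH, t-BuOH, toluene, 0 °C → rt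
Reagents that add atoms: none
Why: Copper hydride asymmetric conjugate reduction, a known reaction of 4-arylcoumarins, in which the ligand-bound copper hydride should deliver hydride to the Si face of C4 and set 4R (ligand antipode assigned by analogy with simple 4-arylcoumarins and checked on the first run, since the two C4 epimers are diastereomers), while t-BuOH protonates the copper enolate to the lactone.

Step 10
Reactants: 13 (4R)-5,7-bis(benzyloxy)-4-(hexa-O-benzyl-(+)-gallocatechin-8-yl)chroman-2-one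
Product: 14 (4R)-5,7-bis(benzyloxy)-4-(hexa-O-benzyl-(+)-gallocatechin-8-yl)chroman-2-ol (both C2 anomers)
Conditions: i-Bu2AlH (1.1 equiv), CH2Cl2, −78 °C; aq. potassium sodium tartrate
Reagents that add atoms: none
Why: Partial reduction of the lactone stops at the lactol because the tetrahedral aluminium alkoxide is stable at −78 °C; C4 is not involved.

Step 11
Reactants: 14 (4R)-5,7-bis(benzyloxy)-4-(hexa-O-benzyl-(+)-gallocatechin-8-yl)chroman-2-ol
Product: 16 (4R)-5,7-bis(benzyloxy)-4-(hexa-O-benzyl-(+)-gallocatechin-8-yl)-4H-chromene, via 2-mesyloxychroman 15 (not isolated)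
Conditions: MsCl, Et3N (excess), CH2Cl2, 0 °C → reflux
Reagents that add atoms: methanesulfonyl chloride, CS(=O)(=O)Cl (its atoms stay in intermediate 15 only)
Why: Lactol-to-glycal dehydration, in which the anomeric mesylate ionises to the oxocarbenium ion and loses the C3 proton to the amine, gives the C2=C3 enol ether under non-acidic conditions that leave the C4 stereocentre and the C4–C8 bond alone.

Step 12
Reactants: 17 5-bromobenzene-1,2,3-triol
Product: 18 5-bromo-1,2,3-tris(benzyloxy)benzene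
Conditions: BnBr, K2CO3, DMF, rt, N2
Reagents that add atoms: benzyl bromide, BrCc1ccccc1
Why: Threefold Williamson etherification of the pyrogallol under inert gas, which keeps the electron-rich triol from oxidising.

Step 13
Reactants: 16 (4R)-5,7-bis(benzyloxy)-4-(hexa-O-benzyl-(+)-gallocatechin-8-yl)-4H-chromene; 18 5-bromo-1,2,3-tris(benzyloxy)benzene; 19 bis(pinacolato)diboron
Product: 20 (2S,3R,4R)-2,3-cis-3,4-trans 3-(pinacolboryl) benzylated bis-flavan
Conditions: NiCl2·DME (10 mol%), 19 (3 equiv), 18 (2 equiv), KOMe (2 equiv), DMA/THF, 30 °C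
Reagents that add atoms: none
Why: Proposed new method: a boryl–nickel species formed from NiCl2·DME, diboron 19 and KOMe is expected to add syn across the C2=C3 enol ether with boron at C3 and nickel at C2, where the ring oxygen stabilises the carbon–nickel bond, after which oxidative addition of bromide 18 and reductive elimination form the C2–aryl bond with retention, so aryl and boron end cis. The closest known reaction type is the nickel-catalysed syn 1,2-arylboration of unconjugated cyclic alkenes and of glycals, which puts the aryl group on the oxygen-bearing carbon and boron on its neighbour; nickel is preferred to a copper/palladium pair because boryl–copper species insert readily only into strained or aryl-conjugated alkenes. No ring is closed. Both new stereocentres (C2 and C3) are controlled by the single C4 stereocentre: peri strain with the C5 benzyloxy group forces ring D pseudoaxial over one face of the alkene, so the boryl–metal unit adds to the other face and the 2,3-cis-3,4-trans array results. The step needs facial selectivity (from pseudoaxial ring D), regioselectivity (from enol ether polarity) and syn stereospecificity (the only hydrogen on C3 lies anti to the C2–nickel bond, so β-hydride elimination cannot scramble C2), and neither benzylic position is ionised at any point.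

Step 14
Reactants: 20 (2S,3R,4R)-2,3-cis-3,4-trans 3-(pinacolboryl) benzylated bis-flavan
Product: 21 (2R,3R,4R) benzylated bis-flavan 3-ol (upper O3 free)
Conditions: NaBO3·4H2O, THF/H2O (1:1), rt
Reagents that add atoms: sodium perborate tetrahydrate, O.O.O.O.[Na+].[O-]OB=O (one oxygen atom is transferred)
Why: Perborate oxidation of the secondary C–B bond proceeds by 1,2-migration of carbon from boron to oxygen with retention, so O3 takes the place of boron cis to ring B and trans to ring D.

Step 15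
Reactants: 22 3,4,5-tris(benzyloxy)benzoic acid
Product: 23 3,4,5-tris(benzyloxy)benzoyl chloride
Conditions: (COCl)2, DMF (cat.), CH2Cl2, 0 °C → rt
Reagents that add atoms: oxalyl chloride, ClC(=O)C(=O)Cl
Why: Acid chloride formation through the chloroiminium (Vilsmeier-type) activation leaves the benzyl ethers untouched.

Step 16
Reactants: 21 (2R,3R,4R) benzylated bis-flavan 3-ol; 23 3,4,5-tris(benzyloxy)benzoyl chloride
Product: 24 tetradeca-O-benzyl epigallocatechin 3-O-gallate-(4β→8)-gallocatechin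
Conditions: Et3N, DMAP, CH2Cl2, rt → 40 °C
Reagents that add atoms: none
Why: DMAP-catalysed acylation through the acylpyridinium ion reaches the hindered axial 3-OH, which is the only free hydroxyl, and acylation on oxygen leaves C3 unchanged.

Step 17
Reactants: 24 tetradeca-O-benzyl epigallocatechin 3-O-gallate-(4β→8)-gallocatechin
Product: 25 epigallocatechin 3-O-gallate-(4β→8)-gallocatechin (target)
Conditions: H2 (1 atm), Pd(OH)2 on carbon, THF/MeOH/H2O, rt
Reagents that add atoms: none
Why: Hydrogenolysis of the fourteen benzyl ethers over Pd(OH)2 under neutral conditions is the known global deprotection for benzylated proanthocyanidin gallates and spares the ester, the pyran rings and the C4–C8 bond.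

**Compound list**

1 | (+)-gallocatechin, (2R,3S) | Oc1cc(O)c2c(c1)O[C@H](c1cc(O)c(O)c(O)c1)[C@@H](O)C2 | starting material
2 | 5,7,3',4',5'-penta-O-benzyl-(+)-gallocatechin, (2R,3S) | c1c(OCc2ccccc2)cc(OCc2ccccc2)c2c1O[C@H](c1cc(OCc3ccccc3)c(OCc3ccccc3)c(OCc3ccccc3)c1)[C@@H](O)C2 | intermediate
3 | hexa-O-benzyl-(+)-gallocatechin, (2R,3S) | c1c(OCc2ccccc2)cc(OCc2ccccc2)c2c1O[C@H](c1cc(OCc3ccccc3)c(OCc3ccccc3)c(OCc3ccccc3)c1)[C@@H](OCc1ccccc1)C2 | intermediate
4 | 8-bromo-hexa-O-benzyl-(+)-gallocatechin | Brc1c(OCc2ccccc2)cc(OCc2ccccc2)c2c1O[C@H](c1cc(OCc3ccccc3)c(OCc3ccccc3)c(OCc3ccccc3)c1)[C@@H](OCc1ccccc1)C2 | intermediate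
5 | 8-lithio-hexa-O-benzyl-(+)-gallocatechin (not isolated) | [Li]c1c(OCc2ccccc2)cc(OCc2ccccc2)c2c1O[C@H](c1cc(OCc3ccccc3)c(OCc3ccccc3)c(OCc3ccccc3)c1)[C@@H](OCc1ccccc1)C2 | intermediate
6 | hexa-O-benzyl-(+)-gallocatechin 8-(pinacol boronate) | CC1(C)OB(OC1(C)C)c1c(OCc2ccccc2)cc(OCc2ccccc2)c2c1O[C@H](c1cc(OCc3ccccc3)c(OCc3ccccc3)c(OCc3ccccc3)c1)[C@@H](OCc1ccccc1)C2 | intermediate
7 | 2',4',6'-trihydroxyacetophenone | CC(=O)c1c(O)cc(O)cc1O | starting material
8 | 1-[2,4-bis(benzyloxy)-6-hydroxyphenyl]ethanone | CC(=O)c1c(O)cc(OCc2ccccc2)cc1OCc1ccccc1 | intermediate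
9 | ethyl 3-[2,4-bis(benzyloxy)-6-hydroxyphenyl]-3-oxopropanoate (not isolated) | CCOC(=O)CC(=O)c1c(O)cc(OCc2ccccc2)cc1OCc1ccccc1 | intermediate
10 | 5,7-bis(benzyloxy)-4-hydroxycoumarin | O=c1cc(O)c2c(OCc3ccccc3)cc(OCc3ccccc3)cc2o1 | intermediate
11 | 5,7-bis(benzyloxy)-2-oxo-2H-chromen-4-yl trifluoromethanesulfonate | O=c1cc(OS(=O)(=O)C(F)(F)F)c2c(OCc3ccccc3)cc(OCc3ccccc3)cc2o1 | intermediate
12 | 5,7-bis(benzyloxy)-4-(hexa-O-benzyl-(+)-gallocatechin-8-yl)coumarin (rotamers about C4–C8) | O=c1cc(-c2c(OCc3ccccc3)cc(OCc3ccccc3)c3c2O[C@H](c2cc(OCc4ccccc4)c(OCc4ccccc4)c(OCc4ccccc4)c2)[C@@H](OCc2ccccc2)C3)c2c(OCc3ccccc3)cc(OCc3ccccc3)cc2o1 | intermediate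
13 | (4R)-5,7-bis(benzyloxy)-4-(hexa-O-benzyl-(+)-gallocatechin-8-yl)chroman-2-one | O=C1C[C@@H](c2c(OCc3ccccc3)cc(OCc3ccccc3)c3c2O[C@H](c2cc(OCc4ccccc4)c(OCc4ccccc4)c(OCc4ccccc4)c2)[C@@H](OCc2ccccc2)C3)c2c(OCc3ccccc3)cc(OCc3ccccc3)cc2O1 | intermediate
14 | (4R)-5,7-bis(benzyloxy)-4-(hexa-O-benzyl-(+)-gallocatechin-8-yl)chroman-2-ol (C2 anomers) | OC1C[C@@H](c2c(OCc3ccccc3)cc(OCc3ccccc3)c3c2O[C@H](c2cc(OCc4ccccc4)c(OCc4ccccc4)c(OCc4ccccc4)c2)[C@@H](OCc2ccccc2)C3)c2c(OCc3ccccc3)cc(OCc3ccccc3)cc2O1 | intermediate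
15 | (4R)-2-mesyloxychroman derived from 14 (not isolated) | CS(=O)(=O)OC1C[C@@H](c2c(OCc3ccccc3)cc(OCc3ccccc3)c3c2O[C@H](c2cc(OCc4ccccc4)c(OCc4ccccc4)c(OCc4ccccc4)c2)[C@@H](OCc2ccccc2)C3)c2c(OCc3ccccc3)cc(OCc3ccccc3)cc2O1 | intermediate
16 | (4R)-5,7-bis(benzyloxy)-4-(hexa-O-benzyl-(+)-gallocatechin-8-yl)-4H-chromene | C1=C[C@@H](c2c(OCc3ccccc3)cc(OCc3ccccc3)c3c2O[C@H](c2cc(OCc4ccccc4)c(OCc4ccccc4)c(OCc4ccccc4)c2)[C@@H](OCc2ccccc2)C3)c2c(OCc3ccccc3)cc(OCc3ccccc3)cc2O1 | intermediate
17 | 5-bromobenzene-1,2,3-triol | Oc1cc(Br)cc(O)c1O | starting material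
18 | 5-bromo-1,2,3-tris(benzyloxy)benzene | Brc1cc(OCc2ccccc2)c(OCc2ccccc2)c(OCc2ccccc2)c1 | intermediate
19 | bis(pinacolato)diboron | CC1(C)OB(OC1(C)C)B1OC(C)(C)C(C)(C)O1 | starting material
20 | 3-(pinacolboryl) benzylated bis-flavan, upper unit (2S,3R,4R), 2,3-cis-3,4-trans, lower unit (2R,3S) | CC1(C)OB(OC1(C)C)[C@@H]1[C@@H](c2c(OCc3ccccc3)cc(OCc3ccccc3)c3c2O[C@H](c2cc(OCc4ccccc4)c(OCc4ccccc4)c(OCc4ccccc4)c2)[C@@H](OCc2ccccc2)C3)c2c(OCc3ccccc3)cc(OCc3ccccc3)cc2O[C@@H]1c1cc(OCc2ccccc2)c(OCc2ccccc2)c(OCc2ccccc2)c1 | intermediate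
21 | benzylated bis-flavan 3-ol, upper unit (2R,3R,4R), lower unit (2R,3S) | O[C@@H]1[C@@H](c2c(OCc3ccccc3)cc(OCc3ccccc3)c3c2O[C@H](c2cc(OCc4ccccc4)c(OCc4ccccc4)c(OCc4ccccc4)c2)[C@@H](OCc2ccccc2)C3)c2c(OCc3ccccc3)cc(OCc3ccccc3)cc2O[C@@H]1c1cc(OCc2ccccc2)c(OCc2ccccc2)c(OCc2ccccc2)c1 | intermediate
22 | 3,4,5-tris(benzyloxy)benzoic acid | OC(=O)c1cc(OCc2ccccc2)c(OCc2ccccc2)c(OCc2ccccc2)c1 | starting material
23 | 3,4,5-tris(benzyloxy)benzoyl chloride | ClC(=O)c1cc(OCc2ccccc2)c(OCc2ccccc2)c(OCc2ccccc2)c1 | intermediate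
24 | tetradeca-O-benzyl epigallocatechin 3-O-gallate-(4β→8)-gallocatechin | O=C(O[C@@H]1[C@@H](c2c(OCc3ccccc3)cc(OCc3ccccc3)c3c2O[C@H](c2cc(OCc4ccccc4)c(OCc4ccccc4)c(OCc4ccccc4)c2)[C@@H](OCc2ccccc2)C3)c2c(OCc3ccccc3)cc(OCc3ccccc3)cc2O[C@@H]1c1cc(OCc2ccccc2)c(OCc2ccccc2)c(OCc2ccccc2)c1)c1cc(OCc2ccccc2)c(OCc2ccccc2)c(OCc2ccccc2)c1 | intermediate
25 | (2R,3R,4R)-5,7-dihydroxy-2-(3,4,5-trihydroxyphenyl)-4-[(2R,3S)-3,5,7-trihydroxy-2-(3,4,5-trihydroxyphenyl)chroman-8-yl]chroman-3-yl 3,4,5-trihydroxybenzoate | O=C(O[C@@H]1[C@@H](c2c(O)cc(O)c3c2O[C@H](c2cc(O)c(O)c(O)c2)[C@@H](O)C3)c2c(O)cc(O)cc2O[C@@H]1c1cc(O)c(O)c(O)c1)c1cc(O)c(O)c(O)c1 | target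

**Step count**

Total step count: 17. Longest linear sequence: 12 steps (1, 2, 3, 4, 8, 9, 10, 11, 13, 14, 16, 17).

**Steps most likely to fail**

Step 13 (proposed new method). Three processes may defeat it:
- insertion of the boryl–nickel species into the hindered enol ether may be so slow that direct borylation of bromide 18 wins;
- addition with boron at C2 would be followed by β-aryloxy elimination and opening of ring C (the same elimination threatens boronate 20 if excess alkoxide is present);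
- attack on the face of ring D would give the wrong C2/C3 pair.

The fallback gives up the enol ether and forms the C4–C8 bond by the known Lewis-acid flavan-4-yl cation coupling, taking the upper unit from the chiral pool. It sets out from compound 3 and bought (−)-epigallocatechin (Oc1cc(O)c2c(c1)O[C@H](c1cc(O)c(O)c(O)c1)[C@H](O)C2). Benzylation of the five phenols (BnBr, K2CO3, DMF) would give 5,7,3',4',5'-penta-O-benzyl-(−)-epigallocatechin F1. Oxidation at C4 with DDQ in the presence of 2-ethoxyethanol (CH2Cl2, rt) would give the 4β-(2-ethoxyethoxy) ether F2. Acetylation (Ac2O, DMAP, pyridine) would give the 3-O-acetate F3. Ionisation of F3 with TMSOTf (CH2Cl2, −78 °C) in the presence of an excess of compound 3 should let C8 of 3 attack the C4 cation anti to the C3 acetoxy group and give the 3,4-trans dimer 3-O-acetate F4. Removal of the acetate (K2CO3, MeOH/THF) rejoins the route at compound 21, from which steps 16 and 17 follow.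

Step 9. The hydride may fail to reach the congested C4, which carries a 2,6-dioxygenated aryl group and has a peri benzyloxy neighbour. Alternatively, the C4–C8 axis and the lower unit may override the catalyst, so that facial selectivity is poor. The fallback gives up catalyst control. Setting out from compound 12, a small achiral copper hydride (Cu(OAc)2·H2O, 1,2-bis(diphenylphosphino)benzene, polymethylhydrosiloxane, t-BuOH, toluene) would reduce both faces. Because the lower unit is enantiopure the two products are diastereomers, and chromatography would separate compound 13 from its C4 epimer, the (4S)-dihydrocoumarin F5. The route is rejoined at compound 13.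

Step 8. Protodeboronation of the 2,6-dialkoxyaryl boronate may outrun transmetalation to the hindered vinylpalladium species, or the triflate may hydrolyse in the aqueous base. The fallback changes the nucleophile to an organozinc and works without water. Setting out from compound 4, bromine–lithium exchange (n-BuLi, THF, −78 °C) and addition of ZnCl2 would give the 8-(chlorozincio) arene F6. Negishi coupling of F6 with triflate 11 (Pd(OAc)2, SPhos, THF, 50 °C) rejoins the route at compound 12.

**Further compounds**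

F1 | step 13 | 5,7,3',4',5'-penta-O-benzyl-(−)-epigallocatechin, (2R,3R) | O[C@@H]1Cc2c(OCc3ccccc3)cc(OCc3ccccc3)cc2O[C@@H]1c1cc(OCc2ccccc2)c(OCc2ccccc2)c(OCc2ccccc2)c1
F2 | step 13 | 4β-(2-ethoxyethoxy)-penta-O-benzyl-(−)-epigallocatechin, 3,4-trans | O[C@@H]1[C@@H](OCCOCC)c2c(OCc3ccccc3)cc(OCc3ccccc3)cc2O[C@@H]1c1cc(OCc2ccccc2)c(OCc2ccccc2)c(OCc2ccccc2)c1
F3 | step 13 | 3-O-acetyl-4β-(2-ethoxyethoxy)-penta-O-benzyl-(−)-epigallocatechin | CC(=O)O[C@@H]1[C@@H](OCCOCC)c2c(OCc3ccccc3)cc(OCc3ccccc3)cc2O[C@@H]1c1cc(OCc2ccccc2)c(OCc2ccccc2)c(OCc2ccccc2)c1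
F4 | step 13 | 3-O-acetate of compound 21 (3,4-trans 4→8 dimer) | CC(=O)O[C@@H]1[C@@H](c2c(OCc3ccccc3)cc(OCc3ccccc3)c3c2O[C@H](c2cc(OCc4ccccc4)c(OCc4ccccc4)c(OCc4ccccc4)c2)[C@@H](OCc2ccccc2)C3)c2c(OCc3ccccc3)cc(OCc3ccccc3)cc2O[C@@H]1c1cc(OCc2ccccc2)c(OCc2ccccc2)c(OCc2ccccc2)c1
F5 | step 9 | (4S)-5,7-bis(benzyloxy)-4-(hexa-O-benzyl-(+)-gallocatechin-8-yl)chroman-2-one (C4 epimer of 13) | O=C1C[C@H](c2c(OCc3ccccc3)cc(OCc3ccccc3)c3c2O[C@H](c2cc(OCc4ccccc4)c(OCc4ccccc4)c(OCc4ccccc4)c2)[C@@H](OCc2ccccc2)C3)c2c(OCc3ccccc3)cc(OCc3ccccc3)cc2O1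
F6 | step 8 | 8-(chlorozincio)-hexa-O-benzyl-(+)-gallocatechin | Cl[Zn]c1c(OCc2ccccc2)cc(OCc2ccccc2)c2c1O[C@H](c1cc(OCc3ccccc3)c(OCc3ccccc3)c(OCc3ccccc3)c1)[C@@H](OCc1ccccc1)C2
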